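**Retrosynthetic overview**
- The target acid is cut at the C2=C3 enoate olefin (Wittig) and at the C4–C5 bond of the side chain (allylic bromide plus acetonitrile anion). This leads back to (2R)-2,8-dimethyl-2-(4-methylpent-3-en-1-yl)chroman-6-ol, whose E-methyl group is the handle for chain growth.
- Structural feature: in the 6-hydroxychroman the C6 hydroxyl is para to the O1-bearing C8a, and the C4–C4a bond is ortho to C8a. This is the substitution pattern left by a 1,2-alkyl shift in a 4-alkoxy-4-alkylcyclohexadienone.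
- The chromanol is therefore opened to a 1-oxaspiro[4.5]deca-6,9-dien-8-one (C4 back on the spiro carbon). The dienone comes from a para-alkylphenol with a pendant tertiary alcohol by oxidative dearomatization.
- That phenol comes from (R)-linalool and silylated 4-bromo-3-methylphenol by hydroboration and B-alkyl Suzuki coupling. C2 of the target is the linalool carbinol carbon.
- Ring order: arene (bought), then spiro tetrahydrofuran (step 4), then dihydropyran by ring expansion with rearomatization (step 5).

Key step: step 5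

Assumption: commercial (R)-(−)-linalool of high enantiomeric purity is used, because C2 of the target is inherited from it unchanged; its tertiary hydroxyl is carried unprotected through the hydroboration.

**Route**

Step 1
Reactants: 1 4-bromo-3-methylphenol
Product: 2 (4-bromo-3-methylphenoxy)triisopropylsilane
Conditions: TIPSCl, imidazole, DMF, rt
Reagents that add atoms: chlorotriisopropylsilane (TIPSCl), CC(C)[Si](Cl)(C(C)C)C(C)C
Why: Standard silylation of a phenol; the triisopropylsilyl ether is chosen because it should withstand the aqueous phosphate base of the coupling in step 2.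

Step 2
Reactants: 3 (R)-linalool; 2 (4-bromo-3-methylphenoxy)triisopropylsilane
Product: 5 (3R)-3,7-dimethyl-1-[2-methyl-4-(triisopropylsilyloxy)phenyl]oct-6-en-3-ol, via alkylborane 4 (not isolated)
Conditions: 9-BBN (1.5 equiv), THF, 0 °C → rt; then 2, Pd(OAc)2 (5 mol %), SPhos (10 mol %), aq K3PO4 (3 equiv), THF, 65 °C
Reagents that add atoms: 9-borabicyclo[3.3.1]nonane (9-BBN), B1C2CCCC1CCC2 (its boron and carbons are carried by intermediate 4 only; product 5 keeps one hydrogen from it)
Why: 9-BBN should add anti-Markovnikov to the monosubstituted vinyl group only (the trisubstituted olefin reacts far more slowly), and borane 4 should then undergo B-alkyl Suzuki–Miyaura coupling with the aryl bromide; the carbinol stereocentre takes no part and keeps its configuration.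

Step 3
Reactants: 5 (3R)-3,7-dimethyl-1-[2-methyl-4-(triisopropylsilyloxy)phenyl]oct-6-en-3-ol
Product: 6 4-[(3R)-3-hydroxy-3,7-dimethyloct-6-en-1-yl]-3-methylphenol
Conditions: Bu4NF (TBAF), THF, 0 °C; H2O work-up
Reagents that add atoms: none
Why: Fluoride-mediated cleavage of an aryl silyl ether is fast and leaves the tertiary alcohol and the olefin untouched.

Step 4
Reactants: 6 4-[(3R)-3-hydroxy-3,7-dimethyloct-6-en-1-yl]-3-methylphenol
Product: 7 (2R)-2,6-dimethyl-2-(4-methylpent-3-en-1-yl)-1-oxaspiro[4.5]deca-6,9-dien-8-one (both C5 epimers)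
Conditions: PhI(OAc)2 (1.1 equiv), MeCN, 0 °C
Reagents that add atoms: none
Why: Hypervalent-iodine oxidative dearomatization of the para-alkylphenol, with 5-exo capture of the para carbon by the tertiary hydroxyl (spiroetherification), should give the spirodienone; the new spiro centre forms without control, which is harmless because step 5 makes it planar.

Step 5
Reactants: 7 (2R)-2,6-dimethyl-2-(4-methylpent-3-en-1-yl)-1-oxaspiro[4.5]deca-6,9-dien-8-one
Product: 8 (2R)-2,8-dimethyl-2-(4-methylpent-3-en-1-yl)-3,4-dihydro-2H-chromen-6-ol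
Conditions: BF3·OEt2 (0.3 equiv), CH2Cl2, −78 → −30 °C; aq NaHCO3 quench
Reagents that add atoms: none
Why: BF3 binds the C8 carbonyl and turns the dienone into a hydroxypentadienyl cation with charge at C6 and C10, the two carbons flanking spiro C5; the ring methylene C4 then shifts suprafacially from C5 to the hydrogen-bearing C10, which forms the C4–C4a bond and leaves C5 as an oxocarbenium ion stabilised by O1, and loss of the C10 proton regenerates the arene. This is the dienone–phenol (quinol ether) rearrangement of 4-alkoxy-4-alkylcyclohexadienones. The dihydropyran ring is closed by ring expansion and not by cyclisation: the five-membered spiro ether takes in C10 (the future C4a) as a ring atom through the 1,2-shift. No stereocentre is created; the uncontrolled spiro centre becomes the planar C8a and C2 keeps all four of its bonds, so the linalool configuration is carried through as 2R. The step needs carbon and not oxygen to migrate, and migration to C10 and not to the methyl-bearing C6: only the carbon shift leaves an oxygen-stabilised cation, and only the shift to C10 can end in proton loss while a shift to C6 is reversible, which fixes the 8-methyl, 6-hydroxy pattern. Low temperature and a substoichiometric Lewis acid are chosen so that the tertiary C2–O bond and the side-chain olefin should not ionise.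

Step 6
Reactants: 8 (2R)-2,8-dimethyl-2-(4-methylpent-3-en-1-yl)-3,4-dihydro-2H-chromen-6-ol
Product: 9 tert-butyl{[(2R)-2,8-dimethyl-2-(4-methylpent-3-en-1-yl)-3,4-dihydro-2H-chromen-6-yl]oxy}dimethylsilane
Conditions: TBSCl, imidazole, DMF, rt
Reagents that add atoms: tert-butyl(chloro)dimethylsilane (TBSCl), CC(C)(C)[Si](C)(C)Cl
Why: Silylation masks the oxidation-prone hydroquinone-monoether phenol before the peroxide step, and the aryl tert-butyldimethylsilyl ether can later be removed by hydroxide together with the ester.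

Step 7
Reactants: 9 tert-butyl{[(2R)-2,8-dimethyl-2-(4-methylpent-3-en-1-yl)-3,4-dihydro-2H-chromen-6-yl]oxy}dimethylsilane
Product: 11 (2E)-5-[(2R)-6-{[tert-butyl(dimethyl)silyl]oxy}-2,8-dimethyl-3,4-dihydro-2H-chromen-2-yl]-2-methylpent-2-en-1-ol, via over-oxidised enal 10 (not isolated)
Conditions: SeO2 (0.3 equiv), t-BuOOH (3 equiv), salicylic acid (0.1 equiv), CH2Cl2, 0 °C → rt; then NaBH4, MeOH, 0 °C
Reagents that add atoms: selenium dioxide, O=[Se]=O (delivers the hydroxyl oxygen and is regenerated by tert-butyl hydroperoxide, CC(C)(C)OO)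
Why: Riley-type allylic oxidation (ene reaction, then [2,3]-sigmatropic shift), run catalytically in SeO2, should attack the E-methyl of the trisubstituted olefin and give the E-allylic alcohol; the portion over-oxidised to enal 10 is returned to 11 by the borohydride treatment in the same flask.

Step 8
Reactants: 11 (2E)-5-[(2R)-6-{[tert-butyl(dimethyl)silyl]oxy}-2,8-dimethyl-3,4-dihydro-2H-chromen-2-yl]-2-methylpent-2-en-1-ol
Product: 12 {[(2R)-2-[(3E)-5-bromo-4-methylpent-3-en-1-yl]-2,8-dimethyl-3,4-dihydro-2H-chromen-6-yl]oxy}(tert-butyl)dimethylsilane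
Conditions: CBr4, PPh3, CH2Cl2, 0 °C
Reagents that add atoms: carbon tetrabromide, BrC(Br)(Br)Br
Why: The Appel reaction should convert the primary allylic alcohol into the bromide under neutral conditions by SN2 displacement, without allylic transposition or loss of the E geometry or of the silyl ether.

Step 9
Reactants: 12 {[(2R)-2-[(3E)-5-bromo-4-methylpent-3-en-1-yl]-2,8-dimethyl-3,4-dihydro-2H-chromen-6-yl]oxy}(tert-butyl)dimethylsilane; 13 acetonitrile
Product: 15 (4E)-7-[(2R)-6-{[tert-butyl(dimethyl)silyl]oxy}-2,8-dimethyl-3,4-dihydro-2H-chromen-2-yl]-4-methylhept-4-enenitrile, via (cyanomethyl)lithium 14 (not isolated)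
Conditions: MeCN (3 equiv), n-BuLi (3 equiv), THF, −78 °C; then 12, −78 → −40 °C
Reagents that add atoms: none
Why: SN2 alkylation of lithioacetonitrile by the primary allylic bromide should add the two-carbon nitrile unit, the excess of anion holding back double alkylation and the low temperature sparing the aryl silyl ether.

Step 10
Reactants: 15 (4E)-7-[(2R)-6-{[tert-butyl(dimethyl)silyl]oxy}-2,8-dimethyl-3,4-dihydro-2H-chromen-2-yl]-4-methylhept-4-enenitrile
Product: 17 (4E)-7-[(2R)-6-{[tert-butyl(dimethyl)silyl]oxy}-2,8-dimethyl-3,4-dihydro-2H-chromen-2-yl]-4-methylhept-4-enal, via N-aluminio aldimine 16 (not isolated)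
Conditions: i-Bu2AlH (1.3 equiv), toluene, −78 °C; then aq tartaric acid, 0 °C → rt
Reagents that add atoms: water, O (the aldehyde oxygen, on hydrolysis of 16)
Why: i-Bu2AlH adds a single hydride to the nitrile and the resulting N-aluminio imine resists further reduction, so mild acidic hydrolysis should release the aldehyde while the silyl ether and the isolated olefin stay inert.

Step 11
Reactants: 17 (4E)-7-[(2R)-6-{[tert-butyl(dimethyl)silyl]oxy}-2,8-dimethyl-3,4-dihydro-2H-chromen-2-yl]-4-methylhept-4-enal; 18 ethyl 2-(triphenylphosphoranylidene)propanoate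
Product: 19 ethyl (2E,6E)-9-[(2R)-6-{[tert-butyl(dimethyl)silyl]oxy}-2,8-dimethyl-3,4-dihydro-2H-chromen-2-yl]-2,6-dimethylnona-2,6-dienoate
Conditions: CH2Cl2, rt → 40 °C
Reagents that add atoms: none
Why: Wittig olefination with the stabilised α-methyl ylide should give the trisubstituted enoate with the ester trans to the chain (E), as is usual for stabilised ylides and unhindered aliphatic aldehydes.

Step 12
Reactants: 19 ethyl (2E,6E)-9-[(2R)-6-{[tert-butyl(dimethyl)silyl]oxy}-2,8-dimethyl-3,4-dihydro-2H-chromen-2-yl]-2,6-dimethylnona-2,6-dienoate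
Product: 20 (2E,6E)-9-[(2R)-6-hydroxy-2,8-dimethyl-3,4-dihydro-2H-chromen-2-yl]-2,6-dimethylnona-2,6-dienoic acid (CNP0176653.1)
Conditions: LiOH·H2O (6 equiv), degassed THF/MeOH/H2O, 50 °C, Ar; then 1 M HCl to pH 3, 0 °C
Reagents that add atoms: lithium hydroxide, [Li+].[OH-] (the carboxyl OH oxygen)
Why: Saponification of the ethyl ester and hydroxide cleavage of the aryl silyl ether should occur in the same operation, with oxygen excluded to protect the electron-rich chromanol phenoxide; neither the olefin geometries nor C2 are at risk.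

**Compound list**
1 | 4-bromo-3-methylphenol | Cc1cc(O)ccc1Br | starting material
2 | (4-bromo-3-methylphenoxy)triisopropylsilane | Cc1cc(O[Si](C(C)C)(C(C)C)C(C)C)ccc1Br | intermediate
3 | (R)-linalool, (3R)-3,7-dimethylocta-1,6-dien-3-ol | C=C[C@@](O)(C)CCC=C(C)C | starting material
4 | (3S)-1-(9-borabicyclo[3.3.1]nonan-9-yl)-3,7-dimethyloct-6-en-3-ol (descriptor changes by priority only) | CC(C)=CCC[C@@](C)(O)CCB1C2CCCC1CCC2 | intermediate (not isolated)
5 | (3R)-3,7-dimethyl-1-[2-methyl-4-(triisopropylsilyloxy)phenyl]oct-6-en-3-ol | CC(C)=CCC[C@@](C)(O)CCc1ccc(O[Si](C(C)C)(C(C)C)C(C)C)cc1C | intermediate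
6 | 4-[(3R)-3-hydroxy-3,7-dimethyloct-6-en-1-yl]-3-methylphenol | CC(C)=CCC[C@@](C)(O)CCc1ccc(O)cc1C | intermediate
7 | (2R)-2,6-dimethyl-2-(4-methylpent-3-en-1-yl)-1-oxaspiro[4.5]deca-6,9-dien-8-one, both C5 epimers | C[C@@]1(CCC=C(C)C)CCC2(O1)C(C)=CC(=O)C=C2 | intermediate
8 | (2R)-2,8-dimethyl-2-(4-methylpent-3-en-1-yl)-3,4-dihydro-2H-chromen-6-ol | CC(C)=CCC[C@]1(C)CCc2cc(O)cc(C)c2O1 | intermediate
9 | tert-butyl{[(2R)-2,8-dimethyl-2-(4-methylpent-3-en-1-yl)-3,4-dihydro-2H-chromen-6-yl]oxy}dimethylsilane | CC(C)=CCC[C@]1(C)CCc2cc(O[Si](C)(C)C(C)(C)C)cc(C)c2O1 | intermediate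
10 | (2E)-5-[(2R)-6-{[tert-butyl(dimethyl)silyl]oxy}-2,8-dimethyl-3,4-dihydro-2H-chromen-2-yl]-2-methylpent-2-enal | C/C(=C\CC[C@]1(C)CCc2cc(O[Si](C)(C)C(C)(C)C)cc(C)c2O1)C=O | intermediate (not isolated)
11 | (2E)-5-[(2R)-6-{[tert-butyl(dimethyl)silyl]oxy}-2,8-dimethyl-3,4-dihydro-2H-chromen-2-yl]-2-methylpent-2-en-1-ol | C/C(=C\CC[C@]1(C)CCc2cc(O[Si](C)(C)C(C)(C)C)cc(C)c2O1)CO | intermediate
12 | {[(2R)-2-[(3E)-5-bromo-4-methylpent-3-en-1-yl]-2,8-dimethyl-3,4-dihydro-2H-chromen-6-yl]oxy}(tert-butyl)dimethylsilane | C/C(=C\CC[C@]1(C)CCc2cc(O[Si](C)(C)C(C)(C)C)cc(C)c2O1)CBr | intermediate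
13 | acetonitrile | CC#N | starting material
14 | (cyanomethyl)lithium | [Li]CC#N | intermediate (not isolated)
15 | (4E)-7-[(2R)-6-{[tert-butyl(dimethyl)silyl]oxy}-2,8-dimethyl-3,4-dihydro-2H-chromen-2-yl]-4-methylhept-4-enenitrile | C/C(=C\CC[C@]1(C)CCc2cc(O[Si](C)(C)C(C)(C)C)cc(C)c2O1)CCC#N | intermediate
16 | N-(diisobutylaluminio) aldimine of aldehyde 17 | C/C(=C\CC[C@]1(C)CCc2cc(O[Si](C)(C)C(C)(C)C)cc(C)c2O1)CCC=N[Al](CC(C)C)CC(C)C | intermediate (not isolated)
17 | (4E)-7-[(2R)-6-{[tert-butyl(dimethyl)silyl]oxy}-2,8-dimethyl-3,4-dihydro-2H-chromen-2-yl]-4-methylhept-4-enal | C/C(=C\CC[C@]1(C)CCc2cc(O[Si](C)(C)C(C)(C)C)cc(C)c2O1)CCC=O | intermediate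
18 | ethyl 2-(triphenylphosphoranylidene)propanoate | CCOC(=O)C(C)=P(c1ccccc1)(c1ccccc1)c1ccccc1 | starting material
19 | ethyl (2E,6E)-9-[(2R)-6-{[tert-butyl(dimethyl)silyl]oxy}-2,8-dimethyl-3,4-dihydro-2H-chromen-2-yl]-2,6-dimethylnona-2,6-dienoate | C/C(=C\CC[C@]1(C)CCc2cc(O[Si](C)(C)C(C)(C)C)cc(C)c2O1)CC/C=C(\C)C(=O)OCC | intermediate
20 | (2E,6E)-9-[(2R)-6-hydroxy-2,8-dimethyl-3,4-dihydro-2H-chromen-2-yl]-2,6-dimethylnona-2,6-dienoic acid | C/C(=C\CC[C@]1(C)CCc2cc(O)cc(C)c2O1)CC/C=C(\C)C(=O)O | target

**Totals**
Total step count: 12. Longest linear sequence: 12 steps (1 to 20; linalool 3 enters at step 2, acetonitrile 13 at step 9, ylide 18 at step 11).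

**Steps most likely to fail**

1. Step 5 (ring expansion). Ionisation of the tertiary C2–O bond, migration toward the methyl-bearing carbon followed by a methyl shift, or acid-induced reaction of the side-chain olefin may outrun the desired 1,2-shift. The fallback forms the aryl–O1 bond by metal catalysis instead, so C2 is again never touched. It sets out from alkylborane 4 (made from 3 as in step 2) and returns at 8.
   - Commercial 4-methoxy-2-methylaniline (Cc1cc(OC)ccc1N) would be iodinated at the free position ortho to nitrogen (ICl, AcOH) to give 2-iodo-4-methoxy-6-methylaniline F1.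
   - Sandmeyer bromination (t-BuONO, CuBr2, MeCN) would give 2-bromo-1-iodo-5-methoxy-3-methylbenzene F2.
   - Borane 4 would be coupled selectively at the C–I bond (PdCl2(dppf), aq K3PO4, THF, rt) to give (3R)-1-(2-bromo-5-methoxy-3-methylphenyl)-3,7-dimethyloct-6-en-3-ol F3.
   - Pd-catalysed intramolecular C–O coupling of the tertiary alcohol with the aryl bromide (Pd(OAc)2, a di-tert-butylbiarylphosphine, Cs2CO3, toluene, 80 °C) would close the ring to (2R)-6-methoxy-2,8-dimethyl-2-(4-methylpent-3-en-1-yl)-3,4-dihydro-2H-chromene F4.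
   - Demethylation with NaSEt in DMF at 130 °C, which the olefin tolerates, would give 8.

2. Step 7 (allylic oxidation). Incomplete conversion, over-oxidation and attack of the oxidant on the electron-rich arene may leave little allylic alcohol. The fallback sets out from 9 and returns at 11. Cross-metathesis of the isopropylidene terminus of 9 with methacrolein (second-generation Hoveyda–Grubbs catalyst, CH2Cl2, 40 °C) would give the E-enal 10 directly, with loss of isobutene. Luche reduction (NaBH4, CeCl3·7H2O, MeOH, 0 °C) would then give 11.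

3. Step 2 (hydroboration and coupling). The free tertiary hydroxyl may consume borane, and oxidative addition into the hindered, electron-rich C–Br bond may be slow enough for protodeboronation to compete. The fallback sets out from 2 and 3 and returns at 5. A Mizoroki–Heck reaction of 2 with the vinyl group of 3 (Pd(OAc)2, P(o-tol)3, Et3N, DMF, 100 °C) would give (1E,3R)-3,7-dimethyl-1-[2-methyl-4-(triisopropylsilyloxy)phenyl]octa-1,6-dien-3-ol F5. Chemoselective hydrogenation of its disubstituted styrenyl olefin (H2, RhCl(PPh3)3, benzene/EtOH, rt), which should leave the trisubstituted olefin alone, would give 5.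

Further compounds
F1 | step 5 | 2-iodo-4-methoxy-6-methylaniline | Cc1cc(OC)cc(I)c1N
F2 | step 5 | 2-bromo-1-iodo-5-methoxy-3-methylbenzene | Cc1cc(OC)cc(I)c1Br
F3 | step 5 | (3R)-1-(2-bromo-5-methoxy-3-methylphenyl)-3,7-dimethyloct-6-en-3-ol | CC(C)=CCC[C@@](C)(O)CCc1cc(OC)cc(C)c1Br
F4 | step 5 | (2R)-6-methoxy-2,8-dimethyl-2-(4-methylpent-3-en-1-yl)-3,4-dihydro-2H-chromene | CC(C)=CCC[C@]1(C)CCc2cc(OC)cc(C)c2O1
F0 | step 7 | none | none
F5 | step 2 | (1E,3R)-3,7-dimethyl-1-[2-methyl-4-(triisopropylsilyloxy)phenyl]octa-1,6-dien-3-ol | CC(C)=CCC[C@@](C)(O)/C=C/c1ccc(O[Si](C(C)C)(C(C)C)C(C)C)cc1C
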